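**Retrosynthetic overview**

1. Core numbering (3,7-dioxabicyclo[3.3.0]octane): C1/C5 ring fusion, C2/C6 aryl-bearing, O3/O7, C4/C8 the OCH2 carbons; ring A = C1–C2–O3–C4–C5, ring B = C1–C5–C6–O7–C8. Apart from its aryl groups the core has twofold symmetry, so the trimethoxyphenyl group is placed on C2 and the protected hydroxydimethoxyphenyl group on C6.
2. The plan rests on C8, a CH2 bonded only to C1 and O7. It is brought in last as carbon monoxide, by hydroformylation at C1 of a C1=C2 aryl enol ether (ring A as a 5-aryl-2,3-dihydrofuran) directed from the free C6 hydroxyl. O7 then captures the aldehyde, which closes ring B (C1–C8, C8–O7) and sets C1 and C2.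
3. Ring A is formed first, from a C5-substituted γ-butyrolactone by addition of 3,4,5-trimethoxyphenyllithium at C2 and cyclodehydration. The lactone comes from an Evans syn-aldol of a succinate imide with 3-benzyloxy-4,5-dimethoxybenzaldehyde, which sets C5 and C6.
4. After the key step the C8 lactol hydroxyl is removed by ionic hydrogenation and the phenol is freed by hydrogenolysis.

Key step: step 10

**Route**

Step 1
Reactants: 1 3-hydroxy-4,5-dimethoxybenzaldehyde
Product: 2 3-(benzyloxy)-4,5-dimethoxybenzaldehyde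
Conditions: BnBr, K2CO3, DMF, rt
Reagents that add atoms: benzyl bromide, BrCc1ccccc1
Why: Williamson ether synthesis on the phenoxide gives a benzyl ether that should survive the boron aldol, hydride, aryllithium, fluoride, hydroformylation and Lewis-acid steps and is removed only at the end.

Step 2
Reactants: 3 mono-tert-butyl succinate; 4 (S)-4-benzyl-2-oxazolidinone
Product: 6 tert-butyl 4-[(4S)-4-benzyl-2-oxo-1,3-oxazolidin-3-yl]-4-oxobutanoate, via mixed pivalic anhydride 5 (not isolated)
Conditions: PivCl, Et3N, THF, −20 °C; then LiCl, 4, −20 °C → rt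
Reagents that add atoms: none
Why: N-acylation of the oxazolidinone through the mixed anhydride (LiCl/Et3N activation) should occur at the unhindered succinyl carbonyl and leave the tert-butyl ester untouched.

Step 3
Reactants: 6 tert-butyl 4-[(4S)-4-benzyl-2-oxo-1,3-oxazolidin-3-yl]-4-oxobutanoate; 2 3-(benzyloxy)-4,5-dimethoxybenzaldehyde
Product: 9 tert-butyl (3S,4S)-4-[3-(benzyloxy)-4,5-dimethoxyphenyl]-3-{[(4S)-4-benzyl-2-oxo-1,3-oxazolidin-3-yl]carbonyl}-4-hydroxybutanoate, via Z-boron enolate 7 (not isolated), via boron aldolate 8 (not isolated)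
Conditions: n-Bu2BOTf, iPr2NEt, CH2Cl2, −78 → 0 °C; 2, −78 → 0 °C; then pH 7 phosphate buffer, MeOH, 30% H2O2, 0 °C
Reagents that add atoms: none
Why: Evans syn-aldol, in which soft enolisation of the imide CH2 (not the ester CH2) gives the Z-boron enolate, which should add to the aldehyde through a closed Zimmerman–Traxler chair on the face away from the auxiliary benzyl group (imide dipoles opposed), setting C5 and C6 together as the (3S,4S) syn adduct, while the tert-butyl ester keeps the aldolate from lactonising.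

Step 4
Reactants: 9 tert-butyl (3S,4S)-4-[3-(benzyloxy)-4,5-dimethoxyphenyl]-3-{[(4S)-4-benzyl-2-oxo-1,3-oxazolidin-3-yl]carbonyl}-4-hydroxybutanoate
Product: 10 tert-butyl (3S,4S)-4-[3-(benzyloxy)-4,5-dimethoxyphenyl]-3-{[(4S)-4-benzyl-2-oxo-1,3-oxazolidin-3-yl]carbonyl}-4-[(tert-butyldimethylsilyl)oxy]butanoate
Conditions: TBSOTf (1.2 equiv), 2,6-lutidine, CH2Cl2, −78 → 0 °C
Reagents that add atoms: tert-butyldimethylsilyl triflate, CC(C)(C)[Si](C)(C)OS(=O)(=O)C(F)(F)F
Why: Silylation of the hindered benzylic alcohol with the silyl triflate blocks O7, so that only the primary hydroxyl made next can lactonise, and the low temperature and small excess spare the tert-butyl ester.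

Step 5
Reactants: 10 tert-butyl (3S,4S)-4-[3-(benzyloxy)-4,5-dimethoxyphenyl]-3-{[(4S)-4-benzyl-2-oxo-1,3-oxazolidin-3-yl]carbonyl}-4-[(tert-butyldimethylsilyl)oxy]butanoate
Product: 11 tert-butyl (3R,4S)-4-[3-(benzyloxy)-4,5-dimethoxyphenyl]-4-[(tert-butyldimethylsilyl)oxy]-3-(hydroxymethyl)butanoate
Conditions: LiBH4, MeOH (1 equiv), THF, 0 °C
Reagents that add atoms: none
Why: Reductive cleavage of the N-acyl oxazolidinone by LiBH4 at the exocyclic imide carbonyl should give the C4 primary alcohol and return the auxiliary, while the tert-butyl ester and silyl ether are not reduced and no stereocentre is touched.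

Step 6
Reactants: 11 tert-butyl (3R,4S)-4-[3-(benzyloxy)-4,5-dimethoxyphenyl]-4-[(tert-butyldimethylsilyl)oxy]-3-(hydroxymethyl)butanoate
Product: 12 (4R)-4-{(S)-[3-(benzyloxy)-4,5-dimethoxyphenyl][(tert-butyldimethylsilyl)oxy]methyl}oxolan-2-one
Conditions: PPTS (0.2 equiv), toluene, 80 °C
Reagents that add atoms: none
Why: Acid-catalysed lactonisation (5-exo-trig acyl substitution of the primary hydroxyl on the tert-butyl ester with loss of tert-butanol) should proceed under an acid mild enough to leave the benzylic silyl ether in place.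

Step 7
Reactants: 12 (4R)-4-{(S)-[3-(benzyloxy)-4,5-dimethoxyphenyl][(tert-butyldimethylsilyl)oxy]methyl}oxolan-2-one; 13 5-bromo-1,2,3-trimethoxybenzene
Product: 15 (3R,4S)-4-[3-(benzyloxy)-4,5-dimethoxyphenyl]-4-[(tert-butyldimethylsilyl)oxy]-3-(hydroxymethyl)-1-(3,4,5-trimethoxyphenyl)butan-1-one, via 3,4,5-trimethoxyphenyllithium 14 (not isolated)
Conditions: 13, n-BuLi, THF, −78 °C; then 12, −78 °C; AcOH, −78 °C
Reagents that add atoms: none
Why: Bromine–lithium exchange followed by single addition of the aryllithium to the γ-lactone should stop at the ketone stage, because the lithium hemiketal alkoxide persists at −78 °C until the acidic quench, which installs the C2 aryl group with C5 and C6 unchanged.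

Step 8
Reactants: 15 (3R,4S)-4-[3-(benzyloxy)-4,5-dimethoxyphenyl]-4-[(tert-butyldimethylsilyl)oxy]-3-(hydroxymethyl)-1-(3,4,5-trimethoxyphenyl)butan-1-one
Product: 17 (3R)-3-{(S)-[3-(benzyloxy)-4,5-dimethoxyphenyl][(tert-butyldimethylsilyl)oxy]methyl}-5-(3,4,5-trimethoxyphenyl)-2,3-dihydrofuran, via cyclic hemiketal 16 (not isolated)
Conditions: PPTS (0.1 equiv), benzene, reflux, Dean–Stark trap; then Et3N; Et3N-washed silica
Reagents that add atoms: none
Why: Acid-catalysed cyclodehydration of a γ-hydroxy aryl ketone closes ring A to the hemiketal, which should lose water under azeotropic removal to give the aryl-conjugated C1=C2 enol ether, C1 being the only carbon next to C2 that carries hydrogen.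

Step 9
Reactants: 17 (3R)-3-{(S)-[3-(benzyloxy)-4,5-dimethoxyphenyl][(tert-butyldimethylsilyl)oxy]methyl}-5-(3,4,5-trimethoxyphenyl)-2,3-dihydrofuran
Product: 18 (S)-[3-(benzyloxy)-4,5-dimethoxyphenyl][(3R)-5-(3,4,5-trimethoxyphenyl)-2,3-dihydrofuran-3-yl]methanol
Conditions: Bu4NF, THF, 0 °C → rt; aq. NaHCO3 work-up; Et3N-washed silica
Reagents that add atoms: none
Why: Fluoride cleavage of the silyl ether is basic and acid-free, so the acid-labile aryl enol ether should survive while the C6 hydroxyl is freed as the anchor for the directing group.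

Step 10
Reactants: 18 (S)-[3-(benzyloxy)-4,5-dimethoxyphenyl][(3R)-5-(3,4,5-trimethoxyphenyl)-2,3-dihydrofuran-3-yl]methanol; 19 carbon monoxide
Product: 22 (3S,3aR,6S,6aS)-3-[3-(benzyloxy)-4,5-dimethoxyphenyl]-6-(3,4,5-trimethoxyphenyl)tetrahydro-1H,3H-furo[3,4-c]furan-1-ol (lactol; both anomers at C8), via substrate diphenylphosphinite 20 (not isolated), via hydroxy aldehyde 21 (not isolated)
Conditions: Rh(CO)2(acac) (3 mol%), Ph2POMe (20 mol%), CO/H2 (1:1, 40 bar), 4 Å MS, THF, 60 °C
Reagents that add atoms: none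
Why: Proposed new method: Ph2POMe should exchange reversibly onto the C6 hydroxyl to give phosphinite 20, whose phosphorus holds the rhodium hydride on the face of the C1=C2 enol ether that carries the C5–C6 bond; syn hydrometalation then puts H on C2 and Rh on C1 within a six-membered P,C-chelate, CO inserts into the Rh–C1 bond, hydrogenolysis of the acyl frees the aldehyde, and phosphinite exchange releases hydroxy aldehyde 21 and returns the directing group. The closest known reaction type is the rhodium-catalysed hydroformylation of homoallylic alcohols steered by a catalytic, reversibly bound phosphinite to branched aldehydes that close to γ-lactols, established for mono- and 1,2-disubstituted alkenes; a trisubstituted 5-aryl-2,3-dihydrofuran lies outside that scope, although cyclic enol ethers as a class do undergo rhodium hydroformylation. Ring B closes by 5-exo-trig addition of the O7 hydroxyl to the C8 aldehyde, giving lactol 22 as an anomeric mixture that converges in step 11. C1 is controlled by the existing C5 stereocentre, because the tether reaches only the alkene face cis to the C6 arm, so C8 ends cis to C6 (cis ring fusion); C2 is controlled by the syn addition, H arriving cis to C8 so that the trimethoxyphenyl group ends trans to C8 (exo). The step needs formylation at C1 rather than C2 and delivery to the more hindered face: the first is secured because Rh at C2 would be a tertiary alkyl leading to a quaternary aldehyde through a seven-membered chelate, the second by the phosphinite tether, with CO pressure and molecular sieves holding back undirected reaction and enol-ether hydrolysis.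

Step 11
Reactants: 22 (3S,3aR,6S,6aS)-3-[3-(benzyloxy)-4,5-dimethoxyphenyl]-6-(3,4,5-trimethoxyphenyl)tetrahydro-1H,3H-furo[3,4-c]furan-1-ol
Product: 23 (1S,3aR,4S,6aR)-1-[3-(benzyloxy)-4,5-dimethoxyphenyl]-4-(3,4,5-trimethoxyphenyl)tetrahydro-1H,3H-furo[3,4-c]furan
Conditions: Et3SiH, BF3·OEt2, CH2Cl2, −78 → −40 °C; then Et3N, aq. NaHCO3
Reagents that add atoms: none
Why: Ionic hydrogenation of the lactol, in which BF3 ionises the anomeric C8–OH to the cyclic oxocarbenium ion and Et3SiH reduces it to CH2, should leave the benzylic C2–O3 and C6–O7 bonds un-ionised at this temperature, so no stereocentre changes.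

Step 12
Reactants: 23 (1S,3aR,4S,6aR)-1-[3-(benzyloxy)-4,5-dimethoxyphenyl]-4-(3,4,5-trimethoxyphenyl)tetrahydro-1H,3H-furo[3,4-c]furan
Product: 24 2,3-dimethoxy-5-[(1S,3aR,4S,6aR)-4-(3,4,5-trimethoxyphenyl)tetrahydro-1H,3H-furo[3,4-c]furan-1-yl]phenol
Conditions: H2 (1 atm), 10% Pd/C, EtOAc, rt; stopped when 23 is consumed
Reagents that add atoms: none
Why: Hydrogenolysis of the aryl benzyl ether over Pd/C under neutral conditions should be much faster than cleavage of the benzylic ring C–O bonds, so the phenol is freed with the furofuran intact.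

**Compound list**

1 | 3-hydroxy-4,5-dimethoxybenzaldehyde | COc1cc(C=O)cc(O)c1OC | starting material
2 | 3-(benzyloxy)-4,5-dimethoxybenzaldehyde | COc1cc(C=O)cc(OCc2ccccc2)c1OC | intermediate
3 | mono-tert-butyl succinate | CC(C)(C)OC(=O)CCC(=O)O | starting material
4 | (S)-4-benzyl-2-oxazolidinone | O=C1N[C@@H](Cc2ccccc2)CO1 | starting material
5 | mixed anhydride of 3 with pivalic acid | CC(C)(C)OC(=O)CCC(=O)OC(=O)C(C)(C)C | intermediate
6 | tert-butyl 4-[(4S)-4-benzyl-2-oxo-1,3-oxazolidin-3-yl]-4-oxobutanoate | CC(C)(C)OC(=O)CCC(=O)N1[C@@H](Cc2ccccc2)COC1=O | intermediate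
7 | Z-dibutylboron enolate of 6 | CCCCB(CCCC)O/C(=C\CC(=O)OC(C)(C)C)N1[C@@H](Cc2ccccc2)COC1=O | intermediate
8 | O-dibutylboryl aldolate of 9 | O=C1OC[C@H](Cc2ccccc2)N1C(=O)[C@@H](CC(=O)OC(C)(C)C)[C@H](OB(CCCC)CCCC)c1cc(OCc2ccccc2)c(OC)c(OC)c1 | intermediate
9 | tert-butyl (3S,4S)-4-[3-(benzyloxy)-4,5-dimethoxyphenyl]-3-{[(4S)-4-benzyl-2-oxo-1,3-oxazolidin-3-yl]carbonyl}-4-hydroxybutanoate | O=C1OC[C@H](Cc2ccccc2)N1C(=O)[C@@H](CC(=O)OC(C)(C)C)[C@H](O)c1cc(OCc2ccccc2)c(OC)c(OC)c1 | intermediate
10 | tert-butyl (3S,4S)-4-[3-(benzyloxy)-4,5-dimethoxyphenyl]-3-{[(4S)-4-benzyl-2-oxo-1,3-oxazolidin-3-yl]carbonyl}-4-[(tert-butyldimethylsilyl)oxy]butanoate | O=C1OC[C@H](Cc2ccccc2)N1C(=O)[C@@H](CC(=O)OC(C)(C)C)[C@H](O[Si](C)(C)C(C)(C)C)c1cc(OCc2ccccc2)c(OC)c(OC)c1 | intermediate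
11 | tert-butyl (3R,4S)-4-[3-(benzyloxy)-4,5-dimethoxyphenyl]-4-[(tert-butyldimethylsilyl)oxy]-3-(hydroxymethyl)butanoate | OC[C@@H](CC(=O)OC(C)(C)C)[C@H](O[Si](C)(C)C(C)(C)C)c1cc(OCc2ccccc2)c(OC)c(OC)c1 | intermediate
12 | (4R)-4-{(S)-[3-(benzyloxy)-4,5-dimethoxyphenyl][(tert-butyldimethylsilyl)oxy]methyl}oxolan-2-one | O=C1C[C@H](CO1)[C@H](O[Si](C)(C)C(C)(C)C)c1cc(OCc2ccccc2)c(OC)c(OC)c1 | intermediate
13 | 5-bromo-1,2,3-trimethoxybenzene | COc1cc(Br)cc(OC)c1OC | starting material
14 | 3,4,5-trimethoxyphenyllithium | [Li]c1cc(OC)c(OC)c(OC)c1 | intermediate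
15 | (3R,4S)-4-[3-(benzyloxy)-4,5-dimethoxyphenyl]-4-[(tert-butyldimethylsilyl)oxy]-3-(hydroxymethyl)-1-(3,4,5-trimethoxyphenyl)butan-1-one | COc1cc(cc(OC)c1OC)C(=O)C[C@H](CO)[C@H](O[Si](C)(C)C(C)(C)C)c1cc(OCc2ccccc2)c(OC)c(OC)c1 | intermediate
16 | (4R)-4-{(S)-[3-(benzyloxy)-4,5-dimethoxyphenyl][(tert-butyldimethylsilyl)oxy]methyl}-2-(3,4,5-trimethoxyphenyl)oxolan-2-ol (hemiketal, both C2 epimers) | COc1cc(cc(OC)c1OC)C1(O)C[C@H](CO1)[C@H](O[Si](C)(C)C(C)(C)C)c1cc(OCc2ccccc2)c(OC)c(OC)c1 | intermediate
17 | (3R)-3-{(S)-[3-(benzyloxy)-4,5-dimethoxyphenyl][(tert-butyldimethylsilyl)oxy]methyl}-5-(3,4,5-trimethoxyphenyl)-2,3-dihydrofuran | COc1cc(cc(OC)c1OC)C1=C[C@H](CO1)[C@H](O[Si](C)(C)C(C)(C)C)c1cc(OCc2ccccc2)c(OC)c(OC)c1 | intermediate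
18 | (S)-[3-(benzyloxy)-4,5-dimethoxyphenyl][(3R)-5-(3,4,5-trimethoxyphenyl)-2,3-dihydrofuran-3-yl]methanol | COc1cc(cc(OC)c1OC)C1=C[C@H](CO1)[C@H](O)c1cc(OCc2ccccc2)c(OC)c(OC)c1 | intermediate
19 | carbon monoxide | [C-]#[O+] | starting material
20 | diphenylphosphinite ester of 18 at the C6 oxygen | COc1cc(cc(OC)c1OC)C1=C[C@H](CO1)[C@H](OP(c1ccccc1)c1ccccc1)c1cc(OCc2ccccc2)c(OC)c(OC)c1 | intermediate
21 | (2S,3S,4R)-4-{(S)-[3-(benzyloxy)-4,5-dimethoxyphenyl](hydroxy)methyl}-2-(3,4,5-trimethoxyphenyl)oxolane-3-carbaldehyde | COc1cc(cc(OC)c1OC)[C@H]2OC[C@@H]([C@@H]2C=O)[C@H](O)c1cc(OCc2ccccc2)c(OC)c(OC)c1 | intermediate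
22 | (3S,3aR,6S,6aS)-3-[3-(benzyloxy)-4,5-dimethoxyphenyl]-6-(3,4,5-trimethoxyphenyl)tetrahydro-1H,3H-furo[3,4-c]furan-1-ol (both anomers) | COc1cc(cc(OC)c1OC)[C@H]2OC[C@H]3[C@@H]2C(O)O[C@@H]3c1cc(OCc4ccccc4)c(OC)c(OC)c1 | intermediate
23 | (1S,3aR,4S,6aR)-1-[3-(benzyloxy)-4,5-dimethoxyphenyl]-4-(3,4,5-trimethoxyphenyl)tetrahydro-1H,3H-furo[3,4-c]furan | COc1cc(cc(OC)c1OC)[C@H]2OC[C@H]3[C@@H]2CO[C@@H]3c1cc(OCc4ccccc4)c(OC)c(OC)c1 | intermediate
24 | 2,3-dimethoxy-5-[(1S,3aR,4S,6aR)-4-(3,4,5-trimethoxyphenyl)tetrahydro-1H,3H-furo[3,4-c]furan-1-yl]phenol (CNP0181235.1) | COc1cc([C@H]2OC[C@H]3[C@@H]2CO[C@@H]3c2cc(OC)c(OC)c(OC)c2)cc(O)c1OC | target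

**Step count and risks**

Total step count: 12. Longest linear sequence: 11 steps (from 1 through steps 1 and 3–12, or from 3 and 4 through steps 2–12).

Steps most likely to fail:

1. Step 10 (proposed new method). The directing phosphinite may not exchange onto the hindered, easily ionised benzylic alcohol, or the trisubstituted enol ether may resist hydrometalation. The result would be no conversion, undirected reaction from the wrong face, or hydrogenation of the alkene. The fallback uses known chemistry, sets out from lactone 12 and comes back at 23; in it the lactone carbonyl becomes C8 and the new aldehyde carbon becomes C2. Deprotonation of 12 with LiN(iPr)2 in THF at −78 °C and aldol addition to 3,4,5-trimethoxybenzaldehyde, the electrophile entering trans to the C5 substituent, should give the trans α-(hydroxybenzyl) lactone F1 as a mixture at the new carbinol carbon. LiAlH4 in THF at 0 °C should open it to the silyl-protected triol F2, and Bu4NF should then give the tetraol F3. Brief treatment of F3 with camphorsulfonic acid in CH2Cl2 at 0 °C should close both tetrahydrofuran rings by capture of the two benzylic cations by the primary hydroxyls, the classical 1,4-diaryl-2,3-bis(hydroxymethyl)butane-1,4-diol route to furofurans, giving 23. Both benzylic centres are re-formed in this closure under the control of C1 and C5, each aryl group being expected to settle trans to the substituent on the neighbouring ring-fusion carbon; a benzylic epimer, if formed, would have to be separated.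

2. Step 8. The protic acid needed for dehydration may cause loss of the benzylic silyl ether, or hydration and oligomerisation of the electron-rich enol ether. The fallback sets out from 15 and comes back at 17. Treatment of 15 with HC(OMe)3 and MeOH with a trace of PPTS at 0 °C should give the cyclic methyl ketal F4. Methanol is then eliminated under buffered aprotic conditions with TMSOTf and iPr2NEt in CH2Cl2 at −20 °C (ketal to enol ether), so the enol ether never meets a protic acid.

3. Step 7. A second addition of the aryllithium to the ketone freed on warming, or enolisation of the lactone, may compete with single addition. The fallback sets out from 12 and comes back at 15. Aminolysis of 12 with MeNHOMe·HCl and Me3Al in CH2Cl2 should give the hydroxy Weinreb amide F5. Excess 14 (the first equivalent is consumed by the hydroxyl) should then add once to the amide through the chelated tetrahedral intermediate and give 15 on work-up.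

**Further compounds**

F1 | step 10 | (3S,4R)-4-{(S)-[3-(benzyloxy)-4,5-dimethoxyphenyl][(tert-butyldimethylsilyl)oxy]methyl}-3-[hydroxy(3,4,5-trimethoxyphenyl)methyl]oxolan-2-one (3,4-trans; carbinol epimers) | O=C1[C@H](C(O)c2cc(OC)c(OC)c(OC)c2)[C@H](CO1)[C@H](O[Si](C)(C)C(C)(C)C)c1cc(OCc2ccccc2)c(OC)c(OC)c1
F2 | step 10 | (2R,3R)-2-{(S)-[3-(benzyloxy)-4,5-dimethoxyphenyl][(tert-butyldimethylsilyl)oxy]methyl}-3-[hydroxy(3,4,5-trimethoxyphenyl)methyl]butane-1,4-diol (carbinol epimers) | OC[C@H](C(O)c1cc(OC)c(OC)c(OC)c1)[C@H](CO)[C@H](O[Si](C)(C)C(C)(C)C)c1cc(OCc2ccccc2)c(OC)c(OC)c1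
F3 | step 10 | (2R,3R)-2-{(S)-[3-(benzyloxy)-4,5-dimethoxyphenyl](hydroxy)methyl}-3-[hydroxy(3,4,5-trimethoxyphenyl)methyl]butane-1,4-diol (carbinol epimers) | OC[C@H](C(O)c1cc(OC)c(OC)c(OC)c1)[C@H](CO)[C@H](O)c1cc(OCc2ccccc2)c(OC)c(OC)c1
F4 | step 8 | (4R)-4-{(S)-[3-(benzyloxy)-4,5-dimethoxyphenyl][(tert-butyldimethylsilyl)oxy]methyl}-2-methoxy-2-(3,4,5-trimethoxyphenyl)oxolane (both C2 epimers) | COc1cc(cc(OC)c1OC)C1(OC)C[C@H](CO1)[C@H](O[Si](C)(C)C(C)(C)C)c1cc(OCc2ccccc2)c(OC)c(OC)c1
F5 | step 7 | (3R,4S)-4-[3-(benzyloxy)-4,5-dimethoxyphenyl]-4-[(tert-butyldimethylsilyl)oxy]-3-(hydroxymethyl)-N-methoxy-N-methylbutanamide | CON(C)C(=O)C[C@H](CO)[C@H](O[Si](C)(C)C(C)(C)C)c1cc(OCc2ccccc2)c(OC)c(OC)c1
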